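**Retrosynthetic overview**
- Ring A is bought as 1,2,3,4-tetramethoxybenzene 1; C–H oxygenation (through 2 and 3) gives phenol 4, and ortho-formylation (through 5) gives salicylaldehyde 6, the acyl anion precursor.
- Ring B is bought as 4-iodophenyl acetate 7; Sonogashira coupling with ethynyltrimethylsilane 8 gives 9, and silicon-to-iodine exchange gives alkynyl(phenyl)iodonium triflate 10, an alkynyl cation equivalent.
- Key disconnection: the C3–C4 bond, cut to the carbene-derived acyl anion of 6 and the electrophilic acetylenic carbon of 10; their union is ynone 11.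
- Ring C (the pyranone) is the only ring formed, and it is formed last: O1–C2 closure of 11 by 6-endo-dig oxa-Michael addition gives 12, and acetate removal gives target 13.

Assumption: the target has no stereocentre and no stereogenic double bond, so "single enantiomer" means the one achiral compound drawn; no step has to set configuration.

**Route**

Step 1
Reactants: 1 1,2,3,4-tetramethoxybenzene
Product: 4 2,3,4,5-tetramethoxyphenol, via aryllithium 2 (not isolated), via lithium aryltrimethoxyborate 3 (not isolated)
Conditions: n-BuLi (1.2 equiv), TMEDA, THF, 0 °C → rt; B(OMe)3, −78 °C → rt; AcOH, 30% aq. H2O2, 0 °C → rt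
Reagents that add atoms: hydrogen peroxide, OO
Why: directed ortho-lithiation (the two ring C–H are equivalent, each next to OMe), boration, then peroxide oxidation with 1,2-aryl shift from boron to oxygen; no stereocentre is formed.

Step 2
Reactants: 4 2,3,4,5-tetramethoxyphenol
Product: 6 2-hydroxy-3,4,5,6-tetramethoxybenzaldehyde, via hydroxymethylphenol 5 (not isolated)
Conditions: MgCl2 (2 equiv), Et3N (4 equiv), (CH2O)n (7 equiv), MeCN, reflux; aq. HCl work-up
Reagents that add atoms: paraformaldehyde (reacts as formaldehyde), C=O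
Why: Casnati–Skattebøl magnesium-mediated ortho-formylation: the magnesium phenoxide delivers formaldehyde to the only free ring position, which is ortho to OH, and a second formaldehyde oxidises the magnesium benzylic alkoxide by hydride transfer.

Step 3
Reactants: 7 4-iodophenyl acetate; 8 ethynyltrimethylsilane
Product: 9 4-[(trimethylsilyl)ethynyl]phenyl acetate
Conditions: PdCl2(PPh3)2 (2 mol%), CuI (4 mol%), Et3N, THF, rt
Reagents that add atoms: none
Why: Sonogashira coupling (oxidative addition of the aryl iodide to zerovalent palladium formed in situ, transmetalation from the copper acetylide, reductive elimination); the aryl acetate and the C–Si bond survive Et3N at rt.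

Step 4
Reactants: 9 4-[(trimethylsilyl)ethynyl]phenyl acetate
Product: 10 [(4-acetoxyphenyl)ethynyl](phenyl)iodonium trifluoromethanesulfonate
Conditions: PhI(OAc)2 (1.0 equiv), Tf2O (0.5 equiv), CH2Cl2, 0 °C, 30 min; then 9, 0 °C, 1 h; precipitate with Et2O, store at −20 °C
Reagents that add atoms: (diacetoxyiodo)benzene, CC(=O)OI(OC(C)=O)c1ccccc1; trifluoromethanesulfonic anhydride, O=S(=O)(OS(=O)(=O)C(F)(F)F)C(F)(F)F
Why: PhI(OAc)2 and Tf2O form the oxo-bridged bis(triflate) of trivalent iodine, which the alkynylsilane attacks at iodine with β-silicon-assisted ipso substitution (alkynylsilane-to-alkynyliodonium exchange); the para-acetoxy group keeps the salt less electron-rich, hence more stable, than a para-alkoxy analogue.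

Step 5
Reactants: 6 2-hydroxy-3,4,5,6-tetramethoxybenzaldehyde; 10 [(4-acetoxyphenyl)ethynyl](phenyl)iodonium trifluoromethanesulfonate
Product: 13 4'-hydroxy-5,6,7,8-tetramethoxyflavone, via hydroxyaryl ynone 11 (not isolated), via 4'-acetoxyflavone 12 (not isolated)
Conditions: 6 (1.2 equiv), 10 (1.0 equiv), 2-(pentafluorophenyl)-6,7-dihydro-5H-pyrrolo[2,1-c][1,2,4]triazol-2-ium tetrafluoroborate (10 mol%), TMEDA (1.2 equiv), toluene, −40 → 0 °C; then K2CO3 (2.5 equiv), rt; then MeOH, rt; aq. NH4Cl
Reagents that add atoms: none
Why: Proposed new method: the triazolylidene adds to the aldehyde of 6 to give a Breslow intermediate (acyl anion equivalent) that attacks the electrophilic acetylenic carbon of 10 and expels iodobenzene, so two carbons that are both electrophilic in their resting forms are joined as ynone 11; K2CO3 in the still aprotic medium then closes ring C by 6-endo-dig oxa-Michael addition of the ortho phenoxide (12), and added MeOH cleaves the aryl acetate by base-catalysed transesterification; the closest known reaction types are carbene-catalysed C–H alkynylation of aryl aldehydes with alkynyliodonium salts, carbonate-mediated cyclisation of ortho-hydroxyaryl ynones to flavones, and Zemplén-type deacetylation, the new element being their telescoping on a free, doubly ortho-substituted salicylaldehyde; no stereocentre is formed.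

**Compound list**
1 | 1,2,3,4-tetramethoxybenzene | COc1ccc(OC)c(OC)c1OC | starting material
2 | (2,3,4,5-tetramethoxyphenyl)lithium | [Li]c1cc(OC)c(OC)c(OC)c1OC | intermediate
3 | lithium trimethoxy(2,3,4,5-tetramethoxyphenyl)borate | [Li+].CO[B-](OC)(OC)c1cc(OC)c(OC)c(OC)c1OC | intermediate
4 | 2,3,4,5-tetramethoxyphenol | COc1cc(O)c(OC)c(OC)c1OC | intermediate
5 | 2-(hydroxymethyl)-3,4,5,6-tetramethoxyphenol (present as its magnesium salt) | COc1c(O)c(CO)c(OC)c(OC)c1OC | intermediate
6 | 2-hydroxy-3,4,5,6-tetramethoxybenzaldehyde | COc1c(O)c(C=O)c(OC)c(OC)c1OC | intermediate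
7 | 4-iodophenyl acetate | CC(=O)Oc1ccc(I)cc1 | starting material
8 | ethynyltrimethylsilane | C#C[Si](C)(C)C | starting material
9 | 4-[(trimethylsilyl)ethynyl]phenyl acetate | CC(=O)Oc1ccc(C#C[Si](C)(C)C)cc1 | intermediate
10 | [(4-acetoxyphenyl)ethynyl](phenyl)iodonium trifluoromethanesulfonate | CC(=O)Oc1ccc(C#C[I+]c2ccccc2)cc1.[O-]S(=O)(=O)C(F)(F)F | intermediate
11 | 4-[3-(2-hydroxy-3,4,5,6-tetramethoxyphenyl)-3-oxoprop-1-yn-1-yl]phenyl acetate | CC(=O)Oc1ccc(C#CC(=O)c2c(O)c(OC)c(OC)c(OC)c2OC)cc1 | intermediate
12 | 4-(5,6,7,8-tetramethoxy-4-oxo-4H-chromen-2-yl)phenyl acetate (4'-acetoxy-5,6,7,8-tetramethoxyflavone) | COc1c(OC)c(OC)c2c(=O)cc(-c3ccc(OC(C)=O)cc3)oc2c1OC | intermediate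
13 | 2-(4-hydroxyphenyl)-5,6,7,8-tetramethoxy-4H-chromen-4-one (4'-hydroxy-5,6,7,8-tetramethoxyflavone) | COc1c(OC)c(OC)c2c(=O)cc(-c3ccc(O)cc3)oc2c1OC | target

**Step count**
Total steps: 5. Longest linear sequence: 3 steps (1 → 4 → 6 → 13; the ring B branch 7 → 9 → 10 is 2 steps and joins in step 5).

**Steps most likely to fail, with fallbacks**

Step 5 (highest risk). Failure modes:
- The aldehyde of 6 has two ortho substituents, so Breslow intermediate formation may be slow.
- The phenoxide of 6 may attack 10 at oxygen.
- The carbene may shuttle the acetyl group.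
- Ring closure may go partly 5-exo to the aurone.

Fallback, setting out from 6 and returning at 12: keep the acyl anion logic but make the C3–C4 bond intramolecularly at an sp3 carbon. Bought 4-acetoxystyrene with NBS in aqueous acetone gives racemic 4-(2-bromo-1-hydroxyethyl)phenyl acetate F1. Mitsunobu etherification of 6 with it (PPh3, DIAD, THF, 0 °C → rt) gives racemic 4-[2-bromo-1-(2-formyl-3,4,5,6-tetramethoxyphenoxy)ethyl]phenyl acetate F2. With 3-ethyl-5-(2-hydroxyethyl)-4-methylthiazolium bromide (20 mol%) and K2CO3 in THF at 60 °C, the Breslow intermediate displaces the primary bromide and closes ring C as racemic 4-(5,6,7,8-tetramethoxy-4-oxochroman-2-yl)phenyl acetate F3. DDQ in dioxane at reflux dehydrogenates C2–C3, which removes the stereocentre and gives 12; the K2CO3/MeOH stage of step 5 then gives 13.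

Step 4. Failure modes: the strongly acidic bis(triflate) reagent may damage the acetate or the alkyne, and the triflate salt may decompose on isolation.

Fallback, setting out from 9 and returning at 11: desilylate 9 with tetrabutylammonium fluoride buffered with AcOH (THF, 0 °C) to 4-ethynylphenyl acetate F4. Treat it with [hydroxy(tosyloxy)iodo]benzene (CH2Cl2, rt) to get [(4-acetoxyphenyl)ethynyl](phenyl)iodonium 4-methylbenzenesulfonate F5, a crystalline salt made without strong acid. It replaces 10 in step 5 and the route is rejoined at ynone 11.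

Step 2. Failure modes: the single free position of 4 sits between OH and an OMe-bearing carbon, and the very electron-rich phenol may give diarylmethane by-products or be oxidised.

Fallback, setting out from 4 and returning at 6: switch from phenoxide-directed formylation to directed ortho-metalation. MOMCl and iPr2NEt in CH2Cl2 give 1,2,3,4-tetramethoxy-5-(methoxymethoxy)benzene F6. n-BuLi (THF, −78 → 0 °C) removes the only ring proton, which is flanked by OMOM and OMe, and DMF gives 2,3,4,5-tetramethoxy-6-(methoxymethoxy)benzaldehyde F7. HCl in MeOH at rt removes the MOM group and gives 6.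

**Further compounds**
F1 | step 5 | 4-(2-bromo-1-hydroxyethyl)phenyl acetate (racemic) | CC(=O)Oc1ccc(C(O)CBr)cc1
F2 | step 5 | 4-[2-bromo-1-(2-formyl-3,4,5,6-tetramethoxyphenoxy)ethyl]phenyl acetate (racemic) | CC(=O)Oc1ccc(C(CBr)Oc2c(C=O)c(OC)c(OC)c(OC)c2OC)cc1
F3 | step 5 | 4-(5,6,7,8-tetramethoxy-4-oxochroman-2-yl)phenyl acetate (racemic) | COc1c(OC)c(OC)c2C(=O)CC(c3ccc(OC(C)=O)cc3)Oc2c1OC
F4 | step 4 | 4-ethynylphenyl acetate | C#Cc1ccc(OC(C)=O)cc1
F5 | step 4 | [(4-acetoxyphenyl)ethynyl](phenyl)iodonium 4-methylbenzenesulfonate | CC(=O)Oc1ccc(C#C[I+]c2ccccc2)cc1.Cc1ccc(S(=O)(=O)[O-])cc1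
F6 | step 2 | 1,2,3,4-tetramethoxy-5-(methoxymethoxy)benzene | COCOc1cc(OC)c(OC)c(OC)c1OC
F7 | step 2 | 2,3,4,5-tetramethoxy-6-(methoxymethoxy)benzaldehyde | COCOc1c(C=O)c(OC)c(OC)c(OC)c1OC
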